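**Assumptions (one line each)**
- The target is read as: (2R,3R)-dihydroflavonol (taxifolin configuration), with a 2,3-*trans* dihydrobenzofuran (C7 = R bearing the guaiacyl ring, C8 = S bearing CH2OH). The B ring is a taxifolin B ring whose 3'-O and C2' carry the dihydrobenzofuran.
- In taxifolin the phenol acidity order is 7-OH > 4'-OH > 3'-OH ≫ 5-OH (chelated) and 3-OH (aliphatic). I assume this order gives useful regioselectivity in the benzylation and Mitsunobu steps.

**Retrosynthesis**
1. Target ← global hydrogenolysis of tri-O-benzyl compound **11**.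
2. **11** ← *trans*-selective Friedel–Crafts C-arylation of guaiacol at the oxocarbenium generated from lactol **9**. This forms C7–aryl and sets C7 trans to C8.
3. **9** ← oxidative cleavage of the propenyl group of Claisen product **8**. The aldehyde closes onto the free 3'-OH to form the dihydrobenzofuran ring as a lactol.
4. **8** ← aromatic Claisen [3,3] rearrangement of aryl ether **7**. This is the key step: it forms the C2'–C8 bond and transfers the carbinol chirality to C8. **7** ← Mitsunobu coupling (with inversion) of 7,4'-di-O-benzyltaxifolin **6** and chiral allylic alcohol **4**, which is made from (S)-3-butyn-2-ol. Taxifolin supplies C2/C3.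

**Route**

**Step 1**
Reactants: **1** (S)-3-butyn-2-ol
Product: **2** (S)-pent-2-yne-1,4-diol
Conditions: n-BuLi (2.2 equiv), THF, −78→0 °C; then (CH2O)n, 0 °C→rt; NH4Cl work-up
Reagents that add atoms: paraformaldehyde, C=O
Why: The dianion (alkoxide plus acetylide) is hydroxymethylated at the acetylide carbon (organolithium addition to formaldehyde). The carbinol stereocentre is untouched.

**Step 2**
Reactants: **2**
Product: **3** (2E,4S)-pent-2-ene-1,4-diol
Conditions: Red-Al (2.5 equiv), THF, 0 °C→rt; Rochelle salt work-up
Reagents that add atoms: none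
Why: Alkoxide-directed trans-hydroalumination of the propargylic alcohol (Red-Al reduction) gives the E-alkene; the stereocentre is not involved.

**Step 3**
Reactants: **3**
Product: **4** (2S,3E)-5-(benzyloxy)pent-3-en-2-ol
Conditions: BnBr (1.05 equiv), Ag2O (1.5 equiv), CH2Cl2, rt, dark
Reagents that add atoms: benzyl bromide, BrCc1ccccc1
Why: Silver(I) oxide-mediated Williamson etherification goes preferentially at the unhindered primary OH, leaving the secondary (stereogenic) OH free. Any bis-benzyl ether is removed by chromatography.

**Step 4**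
Reactants: **5** (+)-taxifolin, (2R,3R)-dihydroquercetin
Product: **6** 7,4'-di-O-benzyltaxifolin
Conditions: BnBr (2.1 equiv), K2CO3 (2.1 equiv), cat. NaI, acetone, 0 °C→rt, N2
Reagents that add atoms: benzyl bromide, BrCc1ccccc1
Why: Selective Williamson O-benzylation of the two most acidic phenols (7-OH, 4'-OH) with two equivalents. The 3'-OH, 3-OH and chelated 5-OH stay free, and the mild base leaves C2/C3 untouched.

**Step 5**
Reactants: **6**, **4**
Product: **7** 3'-O-[(2R,3E)-5-(benzyloxy)pent-3-en-2-yl]-7,4'-di-O-benzyltaxifolin
Conditions: PPh3 (1.5 equiv), DIAD (1.5 equiv), THF, 0 °C→rt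
Reagents that add atoms: none
Why: Mitsunobu etherification occurs at the only remaining acidic phenol (3'-OH). SN2 inversion converts the (S)-alcohol into the (R)-aryl ether and keeps the E-alkene.

**Step 6**
Reactants: **7**
Product: **8** 2'-[(1S,2E)-1-(benzyloxymethyl)but-2-enyl]-7,4'-di-O-benzyltaxifolin (free 3'-OH)
Conditions: o-Cl2C6H4, BHT, 180 °C (µW, sealed), 1–2 h, Ar
Reagents that add atoms: none
Why: Aromatic Claisen rearrangement. C4' carries OBn, so C2' is the only free ortho position and the rearrangement is regiospecific. The chair transition state puts the methyl group pseudo-equatorial, and the suprafacial transfer from the (R)-carbinol with the E-alkene gives (S)-C8. The free phenol re-forms by tautomerisation of the dienone.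

**Step 7**
Reactants: **8**
Product: **9** 2-hydroxy-2,3-dihydrobenzofuran (lactol, C7 anomeric mixture; C8 = S, CH2OBn at C8)
Conditions: O3, CH2Cl2, −78 °C; then Me2S, −78 °C→rt
Reagents that add atoms: ozone, [O-][O+]=O
Why: Ozonolysis cleaves only the propenyl alkene, giving an α-aryl aldehyde. The ortho 3'-OH traps it at once as the cyclic hemiacetal, forming the dihydrobenzofuran ring. This limits epimerisation at C8 and β-elimination of the benzyloxy group.

**Step 8**
Reactants: **9**, **10** guaiacol (2-methoxyphenol)
Product: **11** tri-O-benzyl target (C7 = R, C8 = S, trans)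
Conditions: guaiacol (10 equiv), BF3·OEt2 (2 equiv), CH2Cl2, −40→0 °C
Reagents that add atoms: none
Why: Lewis acid ionises the lactol to a benzofuranium oxocarbenium. Guaiacol attacks para to its OH (Friedel–Crafts hydroxyalkylation/arylation) from the face anti to the C8 CH2OBn group. This gives the 2,3-*trans* product, which sets C7 = R relative to C8.

**Step 9**
Reactants: **11**
Product: **12** target
Conditions: H2 (1 atm), 10% Pd/C, EtOAc/MeOH 1:1, rt, 3 h
Reagents that add atoms: none
Why: Catalytic hydrogenolysis removes the three benzyl ethers (7-O, 4'-O, C9-O). The chromanone C=O is deactivated by the 5,7-dioxygenation and survives. The benzylic C7–O bond is retained under short, mild conditions.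

**Compound list**

| No. | Name | SMILES | Role |
|---|---|---|---|
| 1 | (S)-3-butyn-2-ol | C[C@H](O)C#C | starting material |
| 2 | (S)-pent-2-yne-1,4-diol | C[C@H](O)C#CCO | intermediate |
| 3 | (2E,4S)-pent-2-ene-1,4-diol | C[C@H](O)/C=C/CO | intermediate |
| 4 | (2S,3E)-5-(benzyloxy)pent-3-en-2-ol | C[C@H](O)/C=C/COCc1ccccc1 | intermediate |
| 5 | (+)-taxifolin (2R,3R) | Oc1ccc(cc1O)[C@H]2Oc3cc(O)cc(O)c3C(=O)[C@@H]2O | starting material |
| 6 | 7,4'-di-O-benzyltaxifolin | O(Cc1ccccc1)c2ccc([C@H]3Oc4cc(OCc5ccccc5)cc(O)c4C(=O)[C@@H]3O)cc2O | intermediate |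
| 7 | 3'-O-allylic aryl ether of 6 | O(Cc1ccccc1)c2ccc([C@H]3Oc4cc(OCc5ccccc5)cc(O)c4C(=O)[C@@H]3O)cc2O[C@H](C)/C=C/COCc6ccccc6 | intermediate |
| 8 | Claisen product (2'-substituted, free 3'-OH) | C/C=C/[C@H](COCc1ccccc1)c2c(O)c(OCc3ccccc3)ccc2[C@H]4Oc5cc(OCc6ccccc6)cc(O)c5C(=O)[C@@H]4O | intermediate |
| 9 | dihydrobenzofuran-2-ol (lactol) | OC1Oc2c(OCc3ccccc3)ccc([C@H]4Oc5cc(OCc6ccccc6)cc(O)c5C(=O)[C@@H]4O)c2[C@H]1COCc7ccccc7 | intermediate |
| 10 | guaiacol | COc1ccccc1O | starting material |
| 11 | tri-O-benzyl target | COc1cc([C@@H]2Oc3c(OCc6ccccc6)ccc([C@H]4Oc5cc(OCc7ccccc7)cc(O)c5C(=O)[C@@H]4O)c3[C@H]2COCc8ccccc8)ccc1O | intermediate |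
| 12 | target CID21589839 | COc1cc([C@@H]2Oc3c(O)ccc([C@H]4Oc5cc(O)cc(O)c5C(=O)[C@@H]4O)c3[C@H]2CO)ccc1O | target |

**Totals:** 9 steps in all. The longest linear sequence is 8 steps (1→2→3→5→6→7→8→9); the branch from taxifolin alone is 6 steps.

**Three steps most likely to fail**
1. **Step 4 (regioselective 7,4'-dibenzylation; base sensitivity of C2/C3).** Over- or under-benzylation, or C2/C3 epimerisation or oxidation, is possible.
   - Fallback: protect the catechol as a diphenylmethylene ketal with 7-O-benzylation, then open it regioselectively with DIBAL to the 4'-O-benzhydryl/3'-OH pair, and continue with the benzhydryl group in place of 4'-OBn.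
2. **Step 6 (thermal Claisen at the hindered C2' site, next to the flavanonol C2, at 180 °C).** The risks are flavanonol epimerisation or ring-opening, and loss of chirality transfer.
3. **Step 8 (Friedel–Crafts arylation of the lactol).** The oxocarbenium can aromatise to the 3-substituted benzofuran by loss of H8. The A ring may compete as a nucleophile, and guaiacol regiochemistry may be mixed.
   - Fallback: add 4-benzyloxy-3-methoxyphenylmagnesium bromide to lactol **9** (ring-opened aldehyde) to give the diol. Close the ring by Mitsunobu or acid-mediated cyclodehydration (p-quinone methide pathway) to the trans dihydrobenzofuran, then hydrogenolyse.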